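**Remarks.** The target SMILES has no stereocentre and no stereogenic double bond, so the compound is achiral and needs no enantiocontrol. Compounds 1 (a catalogue aryne precursor) and 5 (4-bromoresorcinol) are assumed to be purchasable. Coumarin numbering is used: ring A is the benzo ring, ring B the 3-aryl group with primed locants.

## Retrosynthetic overview

- Target 20 comes from tris-MOM coumarin 19 by acetal cleavage; 19 comes from silyl triflate 4, DMF 13 and arylacetate 12 in one operation.
- Feature used: the pyranone atoms O1, C2, C3 and C4 bridge the adjacent ring-A carbons C8a and C4a, and the C5 methoxy group is ortho to C4a, so a C4a≡C8a aryne is polarised to take oxygen at C8a and carbon at C4a.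
- Bonds of the key step: O1–C8a and C4–C4a (C=O insertion of DMF), C3–C4 (enolate addition), O1–C2 (lactonisation). The pyranone is the only ring formed, and it is formed last, onto intact rings A and B.
- 4 comes from 1 by borylation of the one unhindered ring C–H, oxidation and MOM protection; 12 comes from 5 by MOM protection, C3 metalation/prenylation and Pd-catalysed coupling with a zinc ester enolate.

Key step: step 7

## Route

Step 1
Reactants: 1 3-methoxy-2-(trimethylsilyl)phenyl trifluoromethanesulfonate
Product: 2 3-methoxy-5-(4,4,5,5-tetramethyl-1,3,2-dioxaborolan-2-yl)-2-(trimethylsilyl)phenyl trifluoromethanesulfonate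
Conditions: B2pin2 (1.0 equiv), [Ir(cod)OMe]2 (1.5 mol%), dtbpy (3 mol%), THF, 65 °C
Reagents that add atoms: bis(pinacolato)diboron, CC1(C)OB(OC1(C)C)B1OC(C)(C)C(C)(C)O1
Why: Iridium-catalysed C–H borylation is sterically controlled, and only the ring C–H meta to both OTf and OMe has no ortho substituent, so the boryl group should enter there while the aryl triflate and aryl–silicon bonds stay inert.

Step 2
Reactants: 2 3-methoxy-5-(4,4,5,5-tetramethyl-1,3,2-dioxaborolan-2-yl)-2-(trimethylsilyl)phenyl trifluoromethanesulfonate
Product: 3 5-hydroxy-3-methoxy-2-(trimethylsilyl)phenyl trifluoromethanesulfonate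
Conditions: 30% aq H2O2, NaHCO3, THF/H2O, 0 °C → rt
Reagents that add atoms: hydrogen peroxide, OO
Why: Ipso-oxidation of the arylboronic ester (hydroperoxide adds to boron, aryl migrates to oxygen, hydrolysis), with the bicarbonate buffer and low temperature sparing the triflate and, in the absence of fluoride, the C–Si bond.

Step 3
Reactants: 3 5-hydroxy-3-methoxy-2-(trimethylsilyl)phenyl trifluoromethanesulfonate
Product: 4 3-methoxy-5-(methoxymethoxy)-2-(trimethylsilyl)phenyl trifluoromethanesulfonate
Conditions: MOMCl, iPr2NEt, CH2Cl2, 0 °C → rt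
Reagents that add atoms: chloromethyl methyl ether, COCCl
Why: Amine-mediated O-alkylation of the phenol with an α-chloro ether (MOM protection), under which neither the amine nor chloride activates the ortho-silyl triflate.

Step 4
Reactants: 5 4-bromoresorcinol (4-bromobenzene-1,3-diol)
Product: 6 1-bromo-2,4-bis(methoxymethoxy)benzene
Conditions: MOMCl (2.5 equiv), iPr2NEt, CH2Cl2, 0 °C → rt
Reagents that add atoms: chloromethyl methyl ether, COCCl
Why: Twofold MOM protection of the phenols by O-alkylation, which also installs the two directing groups for the next step.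

Step 5
Reactants: 6 1-bromo-2,4-bis(methoxymethoxy)benzene; 7 prenyl bromide (1-bromo-3-methylbut-2-ene)
Product: 9 1-bromo-2,4-bis(methoxymethoxy)-3-(3-methylbut-2-en-1-yl)benzene, via aryllithium 8 (not isolated)
Conditions: LDA, THF, −78 °C; then CuBr·SMe2 (10 mol%), 7, −78 °C → rt
Reagents that add atoms: none
Why: Directed ortho-metalation removes the C3–H flanked by both OMOM groups, using an amide base that does not undergo Br/Li exchange and giving an aryllithium with no ortho halogen to eliminate; copper-catalysed SN2 allylation with prenyl bromide follows.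

Step 6
Reactants: 9 1-bromo-2,4-bis(methoxymethoxy)-3-(3-methylbut-2-en-1-yl)benzene; 10 methyl bromoacetate
Product: 12 methyl [2,4-bis(methoxymethoxy)-3-(3-methylbut-2-en-1-yl)phenyl]acetate, via Reformatsky reagent 11 (not isolated)
Conditions: 10, Zn (TMSCl-activated), THF, 40 °C; then 9, Pd2(dba)3 (2 mol%), XPhos (8 mol%), THF, 60 °C
Reagents that add atoms: none
Why: Negishi-type α-arylation of a zinc ester enolate (oxidative addition of the aryl bromide, transmetalation from the Reformatsky reagent, reductive elimination), whose near-neutral conditions tolerate the MOM acetals and the prenyl olefin.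

Step 7
Reactants: 4 3-methoxy-5-(methoxymethoxy)-2-(trimethylsilyl)phenyl trifluoromethanesulfonate; 12 methyl [2,4-bis(methoxymethoxy)-3-(3-methylbut-2-en-1-yl)phenyl]acetate; 13 N,N-dimethylformamide
Product: 19 3-[2,4-bis(methoxymethoxy)-3-(3-methylbut-2-en-1-yl)phenyl]-5-methoxy-7-(methoxymethoxy)-2H-chromen-2-one, via aryne 14 (not isolated), via benzoxete 15 (not isolated), via ortho-quinone methide 16 (not isolated), via lithium enolate 17 (not isolated), via Mannich adduct 18 (not isolated)
Conditions: 4 (1.5 equiv), anhydrous TBAT (1.6 equiv), DMF, 0 °C → rt; then added to 17 [from 12, LiHMDS (1.1 equiv), THF, −78 °C] at −40 °C, → rt, then 50 °C; H2O work-up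
Reagents that add atoms: none
Why: Fluoride removes the silyl group of 4 and triflate departs to give aryne 14; the DMF oxygen adds to the aryne carbon remote from the methoxy group (future C8a), the aryl anion next to the methoxy group (future C4a) closes onto the iminium carbon to give benzoxete 15, and 4π ring opening gives ortho-quinone methide 16. Enolate 17 then adds to the aminomethylidene carbon of 16 (Mannich-type addition, C3–C4) to give phenoxide 18, which closes the pyranone by 6-exo-trig acyl substitution at the methyl ester (O1–C2) and loses dimethylamine by E1cB elimination (C3=C4), in whichever order. The closest known reaction type is the three-component coupling of arynes, DMF and ester enolates or active-methylene compounds to give coumarins. No stereocentre is created in 19, since the two sp3 centres of 18 are erased by the elimination. The step needs regioselective addition to the aryne, which the inductively withdrawing methoxy group ortho to the triple bond secures by directing nucleophiles to the distal carbon, the OMOM group meta to that carbon having only a minor influence. It also needs C=O insertion to precede direct arylation of the enolate, which is secured by generating 14 in neat DMF before 17 is introduced, and the fluoride/base medium leaves the MOM ethers, the prenyl olefin and the lactone intact.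

Step 8
Reactants: 19 3-[2,4-bis(methoxymethoxy)-3-(3-methylbut-2-en-1-yl)phenyl]-5-methoxy-7-(methoxymethoxy)-2H-chromen-2-one
Product: 20 3-[2,4-dihydroxy-3-(3-methylbut-2-en-1-yl)phenyl]-7-hydroxy-5-methoxy-2H-chromen-2-one
Conditions: HCl (1.25 M in MeOH), MeOH/THF, 0 °C → rt
Reagents that add atoms: none
Why: Acid-catalysed transacetalisation of the three aryl MOM ethers to methanol frees the phenols, under dilute acid near room temperature that should leave the coumarin lactone intact and be too mild to protonate the trisubstituted prenyl olefin at a competing rate.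

## Compound list

1 | 3-methoxy-2-(trimethylsilyl)phenyl trifluoromethanesulfonate | COc1cccc(OS(=O)(=O)C(F)(F)F)c1[Si](C)(C)C | starting material
2 | 3-methoxy-5-(4,4,5,5-tetramethyl-1,3,2-dioxaborolan-2-yl)-2-(trimethylsilyl)phenyl trifluoromethanesulfonate | COc1cc(B2OC(C)(C)C(C)(C)O2)cc(OS(=O)(=O)C(F)(F)F)c1[Si](C)(C)C | intermediate
3 | 5-hydroxy-3-methoxy-2-(trimethylsilyl)phenyl trifluoromethanesulfonate | COc1cc(O)cc(OS(=O)(=O)C(F)(F)F)c1[Si](C)(C)C | intermediate
4 | 3-methoxy-5-(methoxymethoxy)-2-(trimethylsilyl)phenyl trifluoromethanesulfonate | COCOc1cc(OC)c([Si](C)(C)C)c(OS(=O)(=O)C(F)(F)F)c1 | intermediate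
5 | 4-bromoresorcinol (4-bromobenzene-1,3-diol) | Oc1ccc(Br)c(O)c1 | starting material
6 | 1-bromo-2,4-bis(methoxymethoxy)benzene | COCOc1ccc(Br)c(OCOC)c1 | intermediate
7 | prenyl bromide (1-bromo-3-methylbut-2-ene) | CC(C)=CCBr | starting material
8 | [3-bromo-2,6-bis(methoxymethoxy)phenyl]lithium | COCOc1ccc(Br)c(OCOC)c1[Li] | intermediate
9 | 1-bromo-2,4-bis(methoxymethoxy)-3-(3-methylbut-2-en-1-yl)benzene | COCOc1ccc(Br)c(OCOC)c1CC=C(C)C | intermediate
10 | methyl bromoacetate | COC(=O)CBr | starting material
11 | bromo(2-methoxy-2-oxoethyl)zinc (Reformatsky reagent) | COC(=O)C[Zn]Br | intermediate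
12 | methyl [2,4-bis(methoxymethoxy)-3-(3-methylbut-2-en-1-yl)phenyl]acetate | COCOc1ccc(CC(=O)OC)c(OCOC)c1CC=C(C)C | intermediate
13 | N,N-dimethylformamide | CN(C)C=O | starting material
14 | 3-methoxy-5-(methoxymethoxy)benzyne (1-methoxy-5-(methoxymethoxy)cyclohexa-1,5-dien-3-yne) | COCOC1=CC#CC(OC)=C1 | intermediate
15 | 3-methoxy-5-(methoxymethoxy)-N,N-dimethyl-2H-benzoxet-2-amine | CN(C)C1Oc2cc(OCOC)cc(OC)c12 | intermediate
16 | 6-[(dimethylamino)methylidene]-5-methoxy-3-(methoxymethoxy)cyclohexa-2,4-dien-1-one | CN(C)C=C1C(=O)C=C(OCOC)C=C1OC | intermediate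
17 | lithium enolate of 12 (lithium 2-[2,4-bis(methoxymethoxy)-3-(3-methylbut-2-en-1-yl)phenyl]-1-methoxyethen-1-olate) | COCOc1ccc(C=C(O[Li])OC)c(OCOC)c1CC=C(C)C | intermediate
18 | lithium phenoxide of methyl 2-[2,4-bis(methoxymethoxy)-3-(3-methylbut-2-en-1-yl)phenyl]-3-(dimethylamino)-3-[2-hydroxy-6-methoxy-4-(methoxymethoxy)phenyl]propanoate (diastereomer mixture, both centres lost later) | COCOc1cc(O[Li])c(C(N(C)C)C(C(=O)OC)c2ccc(OCOC)c(CC=C(C)C)c2OCOC)c(OC)c1 | intermediate
19 | 3-[2,4-bis(methoxymethoxy)-3-(3-methylbut-2-en-1-yl)phenyl]-5-methoxy-7-(methoxymethoxy)-2H-chromen-2-one | COc1cc(OCOC)cc2oc(=O)c(-c3ccc(OCOC)c(CC=C(C)C)c3OCOC)cc12 | intermediate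
20 | 3-[2,4-dihydroxy-3-(3-methylbut-2-en-1-yl)phenyl]-7-hydroxy-5-methoxy-2H-chromen-2-one | COc1cc(O)cc2oc(=O)c(-c3ccc(O)c(CC=C(C)C)c3O)cc12 | target

## Step count and risks

Total step count: 8. Longest linear sequence: 5 steps (1 → 2 → 3 → 4 → 19 → 20, and equally 5 → 6 → 9 → 12 → 19 → 20).

**Steps most likely to fail**

1. Step 7. The ester enolate may be arylated directly by residual aryne, the quinone methide may decay (for example by capturing a second aryne) before the enolate arrives, or Mannich addition and lactonisation may stall. Fallback, setting out from 4 and 12 and returning at 19: the aryne/DMF insertion is run alone (CsF, DMF, rt) and hydrolysed on aqueous work-up to 2-hydroxy-6-methoxy-4-(methoxymethoxy)benzaldehyde F1. Ester 12 is saponified (LiOH, THF/MeOH/H2O) to [2,4-bis(methoxymethoxy)-3-(3-methylbut-2-en-1-yl)phenyl]acetic acid F2. Esterification of F1 with F2 (EDC·HCl, DMAP, CH2Cl2) gives 2-formyl-3-methoxy-5-(methoxymethoxy)phenyl [2,4-bis(methoxymethoxy)-3-(3-methylbut-2-en-1-yl)phenyl]acetate F3, and DBU then effects the intramolecular Knoevenagel (Perkin–Oglialoro-type) condensation to 19.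

2. Step 5. Metalation by the amide base may be incomplete, deprotonation ortho to bromine with loss of LiBr may compete, or the allylation may take the SN2′ course to the reverse-prenyl isomer. Fallback, setting out from 7 and returning at 9: 1,3-bis(methoxymethoxy)benzene F4 (a catalogue compound, also available from resorcinol and MOMCl) is deprotonated at C2 with n-BuLi (THF, 0 °C) and alkylated with 7 (CuI cat.) to 1,3-bis(methoxymethoxy)-2-(3-methylbut-2-en-1-yl)benzene F5. Electrophilic aromatic bromination of F5 with NBS (MeCN, −20 °C), para to one OMOM group, then gives 9.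

3. Step 8. Acid-promoted addition of a freed 2′- or 4′-hydroxyl across the prenyl double bond (chroman ring closure) may compete with acetal cleavage. Fallback, setting out from 19 and returning at 20: TMSOTf and 2,2′-bipyridyl (CH2Cl2, 0 °C) exchange each aryl MOM ether for a silyl ether under buffered, non-protic conditions to give 3-[3-(3-methylbut-2-en-1-yl)-2,4-bis(trimethylsilyloxy)phenyl]-5-methoxy-7-(trimethylsilyloxy)-2H-chromen-2-one F6, which is hydrolysed with water at rt to 20.

## Further compounds

F1 | step 7 | 2-hydroxy-6-methoxy-4-(methoxymethoxy)benzaldehyde | COCOc1cc(O)c(C=O)c(OC)c1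
F2 | step 7 | [2,4-bis(methoxymethoxy)-3-(3-methylbut-2-en-1-yl)phenyl]acetic acid | COCOc1ccc(CC(=O)O)c(OCOC)c1CC=C(C)C
F3 | step 7 | 2-formyl-3-methoxy-5-(methoxymethoxy)phenyl [2,4-bis(methoxymethoxy)-3-(3-methylbut-2-en-1-yl)phenyl]acetate | COCOc1cc(OC)c(C=O)c(OC(=O)Cc2ccc(OCOC)c(CC=C(C)C)c2OCOC)c1
F4 | step 5 | 1,3-bis(methoxymethoxy)benzene | COCOc1cccc(OCOC)c1
F5 | step 5 | 1,3-bis(methoxymethoxy)-2-(3-methylbut-2-en-1-yl)benzene | COCOc1cccc(OCOC)c1CC=C(C)C
F6 | step 8 | 3-[3-(3-methylbut-2-en-1-yl)-2,4-bis(trimethylsilyloxy)phenyl]-5-methoxy-7-(trimethylsilyloxy)-2H-chromen-2-one | COc1cc(O[Si](C)(C)C)cc2oc(=O)c(-c3ccc(O[Si](C)(C)C)c(CC=C(C)C)c3O[Si](C)(C)C)cc12
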